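**Strategy**

The route rests on reading the exocyclic-methylene carbon C8 and the carbinol carbon C13 as the two carbonyls of a 1,5-diketone (C8–C9–C11–C12–C13), so that ring B is cut at C8–C9 and the side chain at C11–C12. One photochemical operation, an intramolecular de Mayo reaction, adds the C8=C12 enol of a β-diketone to a vinyl group (C9=C11) on C10, closes ring B of the trans-decalin and, by retro-aldol opening of the cyclobutanol, releases the 8,13-diketone with the C9 side chain in place. The precursor is a single cyclohexane (ring A) bearing a spiro acetonide at C4, a 3,5-dioxohexyl chain on C5, and methyl and vinyl on quaternary C10.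

Key step: step 9

Remark: locants follow the labdane numbering of the target (C1–C10 decalin, C11–C16 side chain, C17 exocyclic methylene, C18 equatorial and C19 axial carbon on C4, C20 angular methyl); α/β refer to the usual drawing with C20 β.

Assumption: the antipode of the ferrocenyl diphosphine named in step 4 is taken to deliver the butenyl group to the face that gives C5–H α; if a test run shows the opposite sense, its mirror image is used.

**Route**

Step 1
Reactants: 1 2-(hydroxymethyl)propane-1,3-diol
Product: 2 (2,2-dimethyl-1,3-dioxan-5-yl)methanol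
Conditions: 2,2-dimethoxypropane (1.2 equiv), TsOH·H2O (2 mol%), THF, rt; then Et3N
Reagents that add atoms: 2,2-dimethoxypropane, COC(C)(C)OC
Why: Acid-catalysed transacetalisation ties two of the three equivalent hydroxyls into a six-membered isopropylidene acetal and leaves one primary alcohol, with no stereocentre created.

Step 2
Reactants: 2 (2,2-dimethyl-1,3-dioxan-5-yl)methanol
Product: 3 2,2-dimethyl-1,3-dioxane-5-carbaldehyde
Conditions: TEMPO (10 mol%), PhI(OAc)2 (1.1 equiv), CH2Cl2, rt
Reagents that add atoms: none
Why: Oxoammonium-mediated oxidation of a primary alcohol stops at the aldehyde under anhydrous, near-neutral conditions that leave the acetonide intact.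

Step 3
Reactants: 3 2,2-dimethyl-1,3-dioxane-5-carbaldehyde; 4 pent-1-en-3-one (ethyl vinyl ketone)
Product: 6 3,3,8-trimethyl-2,4-dioxaspiro[5.5]undec-7-en-9-one, via keto aldehyde 5 (not isolated)
Conditions: 4 (1.3 equiv), Et2NH (0.3 equiv), MeCN, 45 °C; then KOH (0.3 equiv), MeOH, rt → 50 °C
Reagents that add atoms: none
Why: Robinson annulation, in which amine-catalysed Michael addition of the α-branched aldehyde builds the quaternary carbon (future C4) and base-mediated aldol condensation of the ethyl-ketone methylene onto the non-enolisable aldehyde closes ring A as the 2-methyl enone; C4 stays non-stereogenic because its two arms are tied in the symmetric dioxane.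

Step 4
Reactants: 6 3,3,8-trimethyl-2,4-dioxaspiro[5.5]undec-7-en-9-one; 7 but-3-en-1-ylmagnesium bromide
Product: 9 (7S)-7-(but-3-en-1-yl)-3,3,8-trimethyl-9-(trimethylsilyloxy)-2,4-dioxaspiro[5.5]undec-8-ene, via bromomagnesium enolate 8 (not isolated)
Conditions: CuBr·SMe2 (5 mol%), (R)-1-[(S)-2-(diphenylphosphino)ferrocenyl]ethyldicyclohexylphosphine (6 mol%), 7 (1.3 equiv, slow addition), tBuOMe, −75 °C; then Me3SiCl (3 equiv), Et3N, DMPU, −75 °C → rt
Reagents that add atoms: chlorotrimethylsilane, C[Si](C)(C)Cl
Why: Copper-catalysed asymmetric conjugate addition of a Grignard reagent to a cyclic enone, in which the chiral diphosphine–copper complex selects the enone face and so sets C5 (H α), followed by O-silylation of the regiodefined magnesium enolate to store the C1=C10 enolate for the next step.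

Step 5
Reactants: 9 silyl enol ether; 10 bromoethene (vinyl bromide)
Product: 11 (7S,8R)-7-(but-3-en-1-yl)-8-ethenyl-3,3,8-trimethyl-2,4-dioxaspiro[5.5]undecan-9-one
Conditions: 10 (3 equiv, 1 M in THF), Pd(OAc)2 (5 mol%), tBu3P (10 mol%), Bu3SnF (1.4 equiv, fluoride relay), CsF (1.4 equiv), toluene, 85 °C, sealed tube
Reagents that add atoms: none
Why: Palladium-catalysed α-vinylation of a ketone through fluoride-promoted coupling of its silyl enol ether with an alkenyl bromide, which keeps the enolate regiochemistry and should deliver the vinyl group to C10 on the face anti to the adjacent C5 butenyl group, so that vinyl is α (trans to butenyl) and C20 is β.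

Step 6
Reactants: 11 α-methyl-α-vinyl ketone
Product: 13 (7R,8R)-7-(but-3-en-1-yl)-8-ethenyl-3,3,8-trimethyl-2,4-dioxaspiro[5.5]undecane, via hydrazone 12 (not isolated)
Conditions: N2H4·H2O (10 equiv), diethylene glycol, 130 °C; then KOH (5 equiv), 200 °C with removal of H2O and excess N2H4, under Ar
Reagents that add atoms: hydrazine hydrate, NN.O (its nitrogen atoms are carried by 12 only and leave as N2)
Why: Wolff–Kishner reduction (Huang–Minlon procedure) removes the C1 carbonyl under basic, non-radical conditions that should leave the two unactivated alkenes, the base-stable acetonide and the non-epimerisable quaternary C10 untouched.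

Step 7
Reactants: 13 ring A diene
Product: 14 4-[(7R,8R)-8-ethenyl-3,3,8-trimethyl-2,4-dioxaspiro[5.5]undecan-7-yl]butan-2-one
Conditions: PdCl2 (10 mol%), Cu(OAc)2·H2O (20 mol%), O2 (1 atm), DMA/H2O 7:1, rt
Reagents that add atoms: water, O
Why: Wacker oxidation converts the unhindered monosubstituted butenyl alkene into the methyl ketone (C8=O) by Markovnikov hydroxypalladation, while the vinyl group on quaternary C10 is too hindered to compete and the chloride-poor copper acetate co-catalyst keeps the medium mild enough for the acetonide.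

Step 8
Reactants: 14 methyl ketone; 15 ethyl acetate
Product: 16 6-[(7R,8R)-8-ethenyl-3,3,8-trimethyl-2,4-dioxaspiro[5.5]undecan-7-yl]hexane-2,4-dione
Conditions: NaH (3 equiv), 15 (5 equiv), EtOH (cat.), THF, 0 → 45 °C; then AcOH/H2O
Reagents that add atoms: none
Why: Crossed Claisen condensation of a methyl ketone with ethyl acetate, driven to the stabilised β-diketonate and therefore selective for acylation at the methyl carbon C12 over the C7 methylene.

Step 9
Reactants: 16 ring A vinyl β-diketone (mainly as its hydrogen-bonded enol)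
Product: 18 18,19-(isopropylidenedioxy)-14,15,17-trinorlabdane-8,13-dione, via cyclobutanol 17 (not isolated)
Conditions: hν (medium-pressure Hg lamp, Pyrex filter, λ > 290 nm), degassed cyclohexane (0.005 M), 15 °C
Reagents that add atoms: none
Why: Excitation of the hydrogen-bonded enol of 16, whose C8=C12 bond is the alkene of a β-hydroxy enone chromophore, leads to stepwise [2+2] addition to the C9=C11 vinyl group (C8–C9 first, then collapse of the 1,4-biradical through C11–C12) to give cyclobutanol 17, whose β-hydroxy ketone unit undergoes strain-driven retro-aldol cleavage of C8–C12 to the 1,5-diketone; this is the intramolecular de Mayo reaction, a known enol–alkene photocycloaddition with retro-aldol opening. Ring B is closed by 6-exo attack of C8 on the internal vinyl carbon C9 through the four-atom tether C7–C6–C5–C10, and the transient cyclobutane by recombination of the biradical at C11 and C12 in the only possible cis fusion. The trans ring fusion is inherited from ring A, because only the chair with the C5 chain and the C10 vinyl group both equatorial lets the two π-bonds meet, which leaves C20 and H-5 trans-diaxial. C9 is the one new stereocentre that survives; it is formed in the cycloaddition but lies next to the C8 carbonyl, so it is not relied upon and is brought to the equatorial 9β-chain configuration under thermodynamic control in step 10. The step needs regioselectivity (six-membered closure from the C8 enol terminus instead of seven-membered closure from C12 or a crossed adduct), which the tether length and the gauche diequatorial arrangement of the two arms should secure, and chemoselectivity for the enol over the product ketones, which the strong enol absorption near 275 nm, Pyrex-filtered light and high dilution should secure.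

Step 10
Reactants: 18 8,13-diketone
Product: 19 ethyl (13E)-18,19-(isopropylidenedioxy)-8-oxo-17-norlabd-13-en-15-oate
Conditions: (iPrO)2P(O)CH2CO2Et (1.5 equiv), NaH (1.4 equiv), THF, 0 °C → rt; then NaOEt (0.3 equiv), EtOH, rt
Reagents that add atoms: ethyl 2-(diisopropoxyphosphoryl)acetate, CCOC(=O)CP(=O)(OC(C)C)OC(C)C
Why: Horner–Wadsworth–Emmons olefination should take place only at the unhindered C13 methyl ketone and favour the (E)-trisubstituted enoate (any minor Z isomer to be removed by chromatography), and once C13 is no longer a ketone, so that aldol closure of the 1,5-diketone is excluded, ethoxide equilibrates C9 through the C8 enolate to the equatorial 9β-chain epimer.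

Step 11
Reactants: 19 keto enoate
Product: 20 ethyl (13E)-18,19-(isopropylidenedioxy)labda-8(17),13-dien-15-oate
Conditions: Ph3PCH3Br (3 equiv), KOtBu (2.8 equiv), toluene, rt → 80 °C
Reagents that add atoms: methyltriphenylphosphonium bromide, C[P+](c1ccccc1)(c1ccccc1)c1ccccc1.[Br-]
Why: Wittig methylenation of the hindered C8 ketone installs C17, the non-stabilised ylide is not expected to add to the β,β-disubstituted enoate, and C9 is already in its thermodynamically preferred configuration.

Step 12
Reactants: 20 dienoate
Product: 21 (13E)-18,19-(isopropylidenedioxy)labda-8(17),13-dien-15-ol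
Conditions: iBu2AlH (2.5 equiv), CH2Cl2, −78 °C; aq. potassium sodium tartrate
Reagents that add atoms: none
Why: 1,2-Reduction of the α,β-unsaturated ester by iBu2AlH gives the allylic alcohol with the E geometry unchanged and without touching the acetonide or the isolated alkene.

Step 13
Reactants: 21 (E)-allylic alcohol
Product: 22 (13R,14R)-13,14-epoxy-18,19-(isopropylidenedioxy)labd-8(17)-en-15-ol
Conditions: Ti(OiPr)4 (10 mol%), D-(−)-diethyl tartrate (12 mol%), tBuOOH (2 equiv, in isooctane), 4 Å molecular sieves, CH2Cl2, −20 °C
Reagents that add atoms: tert-butyl hydroperoxide, CC(C)(C)OO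
Why: Sharpless asymmetric epoxidation is directed by the allylic hydroxyl, so only the C13=C14 alkene reacts, and with D-(−)-tartrate an (E)-3-methylalk-2-en-1-ol of the geraniol type gives the (2R,3R)-epoxide, which sets C13 (R) by reagent control.

Step 14
Reactants: 22 epoxy alcohol
Product: 24 (13R)-18,19-(isopropylidenedioxy)labda-8(17),14-dien-13-ol, via epoxy iodide 23 (not isolated)
Conditions: PPh3 (1.3 equiv), imidazole (1.5 equiv), I2 (1.3 equiv), THF, 0 °C; then Zn dust (10 equiv), AcOH (2 equiv), EtOH, rt → 40 °C
Reagents that add atoms: iodine, [I][I] (iodine is carried by 23 only and is lost again)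
Why: Appel-type iodination of the primary alcohol and zinc-induced reductive opening of the 2,3-epoxy iodide (β-elimination of the C14–O bond) move the alkene to C14=C15 and keep the C13–O bond, so the configuration set in step 13 is carried over unchanged.

Step 15
Reactants: 24 tertiary allylic alcohol
Product: 25 (13R)-labda-8(17),14-diene-13,18,19-triol
Conditions: PPTS (0.2 equiv), MeOH/H2O 10:1, rt → 35 °C
Reagents that add atoms: none
Why: Mild acid-catalysed hydrolysis of the 1,3-dioxane acetonide frees the two hydroxymethyl groups on C4 under conditions expected to be too weak to ionise the tertiary allylic alcohol or isomerise the exocyclic alkene.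

Step 16
Reactants: 25 triol
Product: 27 (13R)-13-hydroxy-19-(triethylsilyloxy)labda-8(17),14-dien-18-yl 4-methylbenzenesulfonate, via monotosylate 26 (not isolated)
Conditions: TsCl (1.15 equiv), pyridine, CH2Cl2, −10 → 0 °C; then Et3SiCl (1.3 equiv), imidazole, 0 °C
Reagents that add atoms: 4-methylbenzenesulfonyl chloride, Cc1ccc(cc1)S(Cl)(=O)=O; chlorotriethylsilane, CC[Si](CC)(CC)Cl
Why: Selective sulfonylation of the less hindered primary alcohol, since in the trans-decalin the equatorial C18 hydroxymethyl is open while the axial C19 hydroxymethyl is 1,3-diaxial to C20, makes C4 a stereocentre by substrate control, and silylation then caps the axial hydroxyl so that it cannot displace the sulfonate as an oxetane in the next step; the tertiary C13 hydroxyl should react with neither reagent.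

Step 17
Reactants: 27 silyl-capped tosylate
Product: 29 (4S,5R,9S,10R,13R)-labda-8(17),14-diene-13,19-diol, via triethylsilyl ether 28 (not isolated)
Conditions: LiEt3BH (6 equiv, 1 M in THF), THF, 0 → 65 °C; H2O; then Bu4NF (1 M in THF), rt
Reagents that add atoms: none
Why: Hydride displacement of the neopentyl-type primary sulfonate by LiEt3BH turns C18 into the equatorial methyl group while alkenes and alkoxides are inert, and fluoride then removes the silyl cap from O19.

Step 18
Reactants: 29 13,19-diol; 30 (E)-2-methylbut-2-enoyl chloride (tigloyl chloride)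
Product: 31 (4S,5R,9S,10R,13R)-13-hydroxylabda-8(17),14-dien-19-yl (E)-2-methylbut-2-enoate (CNP0313179.1)
Conditions: pyridine (3 equiv), DMAP (0.2 equiv), CH2Cl2, 0 °C → rt
Reagents that add atoms: none
Why: Nucleophile-catalysed acylation esterifies the primary C19 alcohol while the tertiary allylic C13 alcohol should not react, and the weak base avoids deconjugation of the (E)-2-methylbut-2-enoyl unit.

**Compound list**

1 | 2-(hydroxymethyl)propane-1,3-diol | OCC(CO)CO | starting material
2 | (2,2-dimethyl-1,3-dioxan-5-yl)methanol | CC1(C)OCC(CO)CO1 | intermediate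
3 | 2,2-dimethyl-1,3-dioxane-5-carbaldehyde | CC1(C)OCC(C=O)CO1 | intermediate
4 | pent-1-en-3-one (ethyl vinyl ketone) | CCC(=O)C=C | starting material
5 | 2,2-dimethyl-5-(3-oxopentyl)-1,3-dioxane-5-carbaldehyde (not isolated) | CCC(=O)CCC1(C=O)COC(C)(C)OC1 | intermediate
6 | 3,3,8-trimethyl-2,4-dioxaspiro[5.5]undec-7-en-9-one (ring A enone: C1 ketone, C5=C10 alkene, C10 methyl, spiro acetonide at C4) | CC1=CC2(CCC1=O)COC(C)(C)OC2 | intermediate
7 | but-3-en-1-ylmagnesium bromide | C=CCC[Mg]Br | starting material
8 | bromomagnesium enolate of the conjugate adduct (C1–OMgBr, C1=C10, C5–H α; not isolated) | C=CCC[C@@H]1C(C)=C(O[Mg]Br)CCC12COC(C)(C)OC2 | intermediate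
9 | (7S)-7-(but-3-en-1-yl)-3,3,8-trimethyl-9-(trimethylsilyloxy)-2,4-dioxaspiro[5.5]undec-8-ene (C5–H α) | C=CCC[C@@H]1C(C)=C(O[Si](C)(C)C)CCC12COC(C)(C)OC2 | intermediate
10 | bromoethene (vinyl bromide) | C=CBr | starting material
11 | (7S,8R)-7-(but-3-en-1-yl)-8-ethenyl-3,3,8-trimethyl-2,4-dioxaspiro[5.5]undecan-9-one (C1 ketone; C5–H α, C10 methyl β, C10 vinyl α, vinyl trans to butenyl) | C=CCC[C@H]1C2(COC(C)(C)OC2)CCC(=O)[C@]1(C)C=C | intermediate
12 | hydrazone of 11 at C1 (not isolated) | C=CCC[C@H]1C2(COC(C)(C)OC2)CCC(=NN)[C@]1(C)C=C | intermediate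
13 | (7R,8R)-7-(but-3-en-1-yl)-8-ethenyl-3,3,8-trimethyl-2,4-dioxaspiro[5.5]undecane | C=CCC[C@H]1C2(COC(C)(C)OC2)CCC[C@]1(C)C=C | intermediate
14 | 4-[(7R,8R)-8-ethenyl-3,3,8-trimethyl-2,4-dioxaspiro[5.5]undecan-7-yl]butan-2-one | CC(=O)CC[C@H]1C2(COC(C)(C)OC2)CCC[C@]1(C)C=C | intermediate
15 | ethyl acetate | CCOC(C)=O | starting material
16 | 6-[(7R,8R)-8-ethenyl-3,3,8-trimethyl-2,4-dioxaspiro[5.5]undecan-7-yl]hexane-2,4-dione (ring A vinyl β-diketone, photosubstrate) | CC(=O)CC(=O)CC[C@H]1C2(COC(C)(C)OC2)CCC[C@]1(C)C=C | intermediate
17 | cyclobutanol photoadduct: trans-decalin with a cyclobutane C8–C9–C11–C12 cis-fused at C8–C9, 8α-OH, 12-acetyl (C12 unassigned), 5α-H, 9α-H, 10β-CH3, spiro acetonide at C4 (not isolated) | CC(=O)C1C[C@H]2[C@]1(O)CC[C@H]3C4(COC(C)(C)OC4)CCC[C@]23C | intermediate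
18 | 18,19-(isopropylidenedioxy)-14,15,17-trinorlabdane-8,13-dione (trans-decalin-8-one, 9β-(3-oxobutyl) chain) | CC(=O)CC[C@H]1C(=O)CC[C@H]2C3(COC(C)(C)OC3)CCC[C@]12C | intermediate
19 | ethyl (13E)-18,19-(isopropylidenedioxy)-8-oxo-17-norlabd-13-en-15-oate | CCOC(=O)/C=C(\C)CC[C@H]1C(=O)CC[C@H]2C3(COC(C)(C)OC3)CCC[C@]12C | intermediate
20 | ethyl (13E)-18,19-(isopropylidenedioxy)labda-8(17),13-dien-15-oate | CCOC(=O)/C=C(\C)CC[C@H]1C(=C)CC[C@H]2C3(COC(C)(C)OC3)CCC[C@]12C | intermediate
21 | (13E)-18,19-(isopropylidenedioxy)labda-8(17),13-dien-15-ol | OC/C=C(\C)CC[C@H]1C(=C)CC[C@H]2C3(COC(C)(C)OC3)CCC[C@]12C | intermediate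
22 | (13R,14R)-13,14-epoxy-18,19-(isopropylidenedioxy)labd-8(17)-en-15-ol | OC[C@H]1O[C@]1(C)CC[C@H]2C(=C)CC[C@H]3C4(COC(C)(C)OC4)CCC[C@]23C | intermediate
23 | 13,14-epoxy-15-iodo-18,19-(isopropylidenedioxy)labd-8(17)-ene, spatial arrangement at C13 and C14 as in 22 (not isolated) | IC[C@H]1O[C@]1(C)CC[C@H]2C(=C)CC[C@H]3C4(COC(C)(C)OC4)CCC[C@]23C | intermediate
24 | (13R)-18,19-(isopropylidenedioxy)labda-8(17),14-dien-13-ol | C=C[C@](C)(O)CC[C@H]1C(=C)CC[C@H]2C3(COC(C)(C)OC3)CCC[C@]12C | intermediate
25 | (13R)-labda-8(17),14-diene-13,18,19-triol | C=C[C@](C)(O)CC[C@H]1C(=C)CC[C@H]2C(CO)(CO)CCC[C@]12C | intermediate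
26 | (13R)-13,19-dihydroxylabda-8(17),14-dien-18-yl 4-methylbenzenesulfonate (not isolated) | C=C[C@](C)(O)CC[C@H]1C(=C)CC[C@H]2[C@@](COS(=O)(=O)c3ccc(C)cc3)(CO)CCC[C@]12C | intermediate
27 | (13R)-13-hydroxy-19-(triethylsilyloxy)labda-8(17),14-dien-18-yl 4-methylbenzenesulfonate | C=C[C@](C)(O)CC[C@H]1C(=C)CC[C@H]2[C@@](COS(=O)(=O)c3ccc(C)cc3)(CO[Si](CC)(CC)CC)CCC[C@]12C | intermediate
28 | (13R)-19-(triethylsilyloxy)labda-8(17),14-dien-13-ol (not isolated) | C=C[C@](C)(O)CC[C@H]1C(=C)CC[C@H]2[C@@](C)(CO[Si](CC)(CC)CC)CCC[C@]12C | intermediate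
29 | (4S,5R,9S,10R,13R)-labda-8(17),14-diene-13,19-diol | C=C[C@](C)(O)CC[C@H]1C(=C)CC[C@H]2[C@@](C)(CO)CCC[C@]12C | intermediate
30 | (E)-2-methylbut-2-enoyl chloride (tigloyl chloride) | C/C=C(\C)C(Cl)=O | starting material
31 | (4S,5R,9S,10R,13R)-13-hydroxylabda-8(17),14-dien-19-yl (E)-2-methylbut-2-enoate (CNP0313179.1) | C=C[C@](C)(O)CC[C@H]1C(=C)CC[C@H]2[C@@](C)(COC(=O)/C(C)=C/C)CCC[C@]12C | target

**Step count**

Total: 18 steps. Longest linear sequence: 18 steps (1 → 31); compounds 4, 7, 10, 15 and 30 are purchased and enter directly.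

**Steps most likely to fail**

1. Step 5. Reductive elimination at the fully substituted, doubly flanked C10 may be too slow, so that protodesilylation of the enol ether or Heck-type consumption of the terminal alkene wins, or the facial selectivity may be low. The fallback sets out from 9 and comes back at 11. Compound 9 is cleaved with MeLi (THF, 0 °C) to the lithium enolate F1, which is trapped at −78 °C with monomeric formaldehyde anti to the butenyl group to give the 10α-hydroxymethyl ketone F2. Dess–Martin oxidation gives the keto aldehyde F3, which has no α-hydrogen at C10, and Wittig methylenation with one equivalent of Ph3P=CH2 (−78 → 0 °C) should react only at the aldehyde to return ketone 11.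

2. Step 9. Ring closure through the four-atom tether may be inefficient, with radiationless decay of the excited enol, crossed addition or secondary photolysis of the product ketones outrunning the productive pathway. The fallback sets out from 16 and comes back at 18. Compound 16 is converted with BF3·OEt2 and iPr2NEt (CH2Cl2, 0 °C) into its difluoroboron chelate F4, a stronger and longer-wavelength chromophore in which both C–O termini are locked. Irradiation at 350 nm in MeCN gives the chelated cyclobutane photoadduct F5, which opens and is hydrolysed on stirring with aqueous NaOAc to diketone 18.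

3. Step 4. Turnover or facial discrimination in the asymmetric conjugate addition may be poor, because the β-carbon is flanked by the spiro quaternary carbon and the enone is α-methylated. The fallback sets out from 6 and comes back at 11. Ligand-free addition of 7 catalysed by CuBr·SMe2 (10 mol%) and accelerated by Me3SiCl (THF, −78 °C) gives the racemic silyl enol ether F6. Vinylation as in step 5 gives the racemic ketone F7, which is resolved by preparative chromatography on a chiral stationary phase (amylose tris(3,5-dimethylphenylcarbamate)) to return enantiopure 11.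

**Further compounds**

F1 | step 5 | lithium enolate from 9 (C1–OLi, C1=C10, C5–H α) | C=CCC[C@@H]1C(C)=C(O[Li])CCC12COC(C)(C)OC2
F2 | step 5 | (7S,8S)-7-(but-3-en-1-yl)-8-(hydroxymethyl)-3,3,8-trimethyl-2,4-dioxaspiro[5.5]undecan-9-one (CH2OH α on C10) | C=CCC[C@H]1C2(COC(C)(C)OC2)CCC(=O)[C@]1(C)CO
F3 | step 5 | (7S,8S)-7-(but-3-en-1-yl)-3,3,8-trimethyl-9-oxo-2,4-dioxaspiro[5.5]undecane-8-carbaldehyde | C=CCC[C@H]1C2(COC(C)(C)OC2)CCC(=O)[C@]1(C)C=O
F4 | step 9 | difluoroboron chelate of β-diketone 16 | CC1=CC(CC[C@H]2C3(COC(C)(C)OC3)CCC[C@]2(C)C=C)=[O+][B-](F)(F)O1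
F5 | step 9 | difluoroboron-chelated cyclobutane photoadduct (cyclobutane C8–C9–C11–C12, O8–B–O13 chelate; C8 and C12 unassigned) | CC1=[O+][B-](F)(F)OC23CC[C@H]4C5(COC(C)(C)OC5)CCC[C@]4(C)[C@H]2CC13
F6 | step 4 | racemic 9 (both enantiomers) | C=CCC[C@@H]1C(C)=C(O[Si](C)(C)C)CCC12COC(C)(C)OC2.C=CCC[C@H]1C(C)=C(O[Si](C)(C)C)CCC12COC(C)(C)OC2
F7 | step 4 | racemic 11 (both enantiomers, vinyl trans to butenyl) | C=CCC[C@H]1C2(COC(C)(C)OC2)CCC(=O)[C@]1(C)C=C.C=CCC[C@@H]1C2(COC(C)(C)OC2)CCC(=O)[C@@]1(C)C=C
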